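The elm run was slow: after 4.00 h its substrate had given 26.7% of open intermediate and 0.4% of target, with a scatter of 1 percentage point on each reading.

elm run (percent of the substrate charged)

| time / h | open intermediate / % | target / % |
|---|---|---|
| 0.333 | 1.1 | 0 |
| 0.667 | 4.0 | 0 |
| 1.50 | 11.8 | 0 |
| 4.00 | 26.7 | 0.4 |

(scatter of a reading: 1 percentage point)

the same everywhere: partner 0.189 M

| flask | substrate | capture agent | remark | time |
|---|---|---|---|---|
| elm | 0.14 M | 0.027 M | run made earlier |  |
| flask | 0.27 M | 0.0270 M |  | 40 h |

1. when, up to 40 h, the flask holds most open intermediate
2. the amount of open intermediate, in percent of the substrate charged, at that time

I followed one substrate molecule and asked for its chance per hour of opening. Taking the step as first order, which one run cannot prove, and counting as remaining substrate the charge less the two last elm readings, I defined the opening chance k (the first-order rate constant) as the logarithm of charged over remaining substrate, divided by the time: 0.0790 h⁻¹, read from the elm run, a half-life of 8.77 h.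

The bench rule for a first-order step says that its percentages do not depend on the charge, so I laid the elm curve over the flask, though the flask's substrate charge was twice that of the elm run. The border lay in the time, because the flask ran ten times as long as the elm readings reached. I still trusted k for opening, and it left 4.24% of the substrate at 40 h. The next fork, where an open molecule leaves, lay beyond the rule. The last target reading, divided by the mean open intermediate in the elm run and by the time, gave a leaving chance of 0.00749 h⁻¹, a weak value, as that target reading lay within its scatter.

The forecast gave 40 h and 58%, holding that “the intermediate is still rising slowly” at the end. My reckoning differed. To keep rising at that height, an open molecule had to leave at less than 0.00578 h⁻¹, and my reading was higher, so I expected the top before 40 h.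

The flask reached its top at 18.0 h with 53.6%.

    substrate → open intermediate (k = 0.00130 min⁻¹)
    partner → second intermediate (k = 0.00120 min⁻¹)
    open intermediate + second intermediate → target (k = 0.00260 L mol⁻¹ min⁻¹)
    2 open intermediate → homo product (k = 7.80 × 10⁻⁴ L mol⁻¹ min⁻¹)
    open intermediate + capture agent → trapped intermediate (k = 0.00540 L mol⁻¹ min⁻¹)

At 40.0 h the flask made open intermediate more slowly than it used it up, at 0.312 of that rate, each step taken net, and held 39.5%. For that time k gave 4.24% of substrate, and the flask held 4.42%. For a neighbouring flask with 0.076 M of partner k gave the same 4.24%, and that flask held 4.42% of its substrate at 40.0 h.

The data stem from a simulated flask for substances that don't exist, and the scatter is random.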